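At late times the flask's readings stand clear of their scatter: after 20.0 min it held 89.9 % of its starting material. The noon run, after 40.0 min, held 74.6 % beside 25.6 % first product and 1.1 % bis adduct. These noon figures sum to 101 %, close to 100 percent, so little unread material stands beside them. At the same 12.0 min the flask held 94.5 % and the noon run, charged at a higher concentration, held less, namely 90.4 %. The loss of starting material therefore grows with concentration in these readings, and the reckoning takes as its working law one rate, k[starting material][coupling partner].

| flask | starting material | coupling partner | remark | time |
|---|---|---|---|---|
| winter | 0.10 M | 0.80 equiv | the very flask that is asked about, followed so far |  |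
| noon | 0.15 M | 0.80 equiv | run made earlier |  |
| flask | 0.10 M | 0.800 equiv |  | 1.0 h |

| run | time / min | starting material / % | first product / % | bis adduct / % |
|---|---|---|---|---|
| winter | 1.50 | 99.2 | 1.0 | 0.4 |
| winter | 5.00 | 97.3 | 3.6 | 0 |
| winter | 8.00 | 96.4 | 4.8 | 0 |
| winter | 12.0 | 94.5 | 7.2 | 0.3 |
| winter | 20.0 | 89.9 | 10.6 | 0.6 |
| noon | 3.00 | 98.0 | 2.4 | 0 |
| noon | 6.00 | 95.6 | 4.6 | 0 |
| noon | 12.0 | 90.4 | 9.3 | 0.4 |
| noon | 20.0 | 85.2 | 13.2 | 0.2 |
| noon | 40.0 | 74.6 | 25.6 | 1.1 |

(readings scatter by 0.5 percentage points)

- percent here means starting material units held: one self-condensation product counts as two
- candidate steps: coupling partner + triple product -> tetra adduct; coupling partner + first product -> bis adduct; starting material + coupling partner -> first product; coupling partner + bis adduct -> triple product; 2 starting material -> self-condensation product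

1. amount of starting material at 1.0 h, in percent of the starting material charged
2. amount of first product at 1.0 h, in percent of the starting material charged
3. amount of bis adduct at 1.0 h, in percent of the starting material charged
4. amount of triple product at 1.0 h, in percent of the starting material charged

A first hand estimate holds [coupling partner] at its charge. The flask's last reading then gives k = 0.0665 M⁻¹ min⁻¹, and at 1.0 h the flask keeps 72.7 % of its starting material.

That held level is the weak link. The coupling partner, charged at 0.80 equiv, is the limiting reagent, and it falls one for one with the starting material. With a and b the fractions of each left of its own charge, integrating the rate gives ln(a/b) = k × (charged [starting material] − charged [coupling partner]) × t. The same last reading, put through this closed form, gives the integrated constant 0.0712 M⁻¹ min⁻¹. At 1.0 h it leaves 75.3 % starting material, more than the hand value. At fixed equivalents the law depends on concentration times time, and the flask at 1.0 h matches the noon run at 40.0 min in that product. The noon reading, from a different run, lies 0.70 percentage points from this reckoning.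

The forecast gives 75.3 % starting material, 23.7 % first product, 1 % bis adduct and 0.03 % triple product, on the ground that “concentration × time is the true clock”. Its starting material matches the reckoning above.

The flask gives 74.2 % starting material, 25.2 % first product, 0.225 % bis adduct and 0 % triple product, and the forecast stands within its margins.

    coupling partner + triple product → tetra adduct (k = 2.39 × 10⁻⁵ M⁻¹ s⁻¹)
    coupling partner + first product → bis adduct (k = 7.19 × 10⁻⁵ M⁻¹ s⁻¹)
    starting material + coupling partner → first product (k = 0.00124 M⁻¹ s⁻¹)
    coupling partner + bis adduct → triple product (k = 2.01 × 10⁻⁵ M⁻¹ s⁻¹)
    2 starting material → self-condensation product (k = 8.54 × 10⁻⁶ M⁻¹ s⁻¹)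

This flask holds 74.2 % starting material mainly because it is read at 1.0 h and not ten times later: left until 10.0 h, it holds 29.9 %. The falling level of coupling partner is a part of the reason: with that level held, this flask keeps 69.6 %. In the neighbour flask at 0.40 M, with the same equivalents and time, 0.0712 M⁻¹ min⁻¹ gives 46.3 % starting material. That flask computes to 45.0 %.

The data were computed from invented constants, and the scatter is random.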